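The earlier runs and the new flask come from a simulation on assumed constants, and the scatter is random.

The vessel was closed, stirred and isothermal, and I wanted a figure for it that I could reckon by hand.

| setting | maple | cedar | oak | flask |
|---|---|---|---|---|
| substrate | 0.067 M | 0.15 M | 0.10 M | 0.10 M |
| other conformer | 1 equiv | 1 equiv | 1.5 equiv | 1.00 equiv |
| remark | run made earlier | run made earlier | run made earlier |  |
| time |  |  |  | 15 h |

| run | time / h | target / % | isomer of the product / % |
|---|---|---|---|
| maple | 1.33 | 40.8 | 46.0 |
| maple | 3.00 | 41.6 | 46.4 |
| maple | 6.00 | 41.1 | 46.3 |
| maple | 15.0 | 41.5 | 45.8 |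
| cedar | 1.33 | 36.0 | 39.2 |
| cedar | 3.00 | 36.8 | 39.1 |
| cedar | 6.00 | 36.3 | 39.8 |
| cedar | 15.0 | 35.8 | 40.1 |
| oak | 4.00 | 38.0 | 42.2 |
| oak | 8.00 | 38.0 | 41.6 |
| oak | 12.0 | 37.8 | 40.6 |
| oak | 15.0 | 36.4 | 41.3 |

(scatter of a reading: 0.5 percentage points)

- in a conversion other conformer counts as not yet reacted

1. amount of target at 15 h, in percent of the substrate and other conformer together charged
2. amount of isomer of the product at 15 h, in percent of the substrate and other conformer together charged
3. amount of target if the flask were left three thousand times as long, in percent of the substrate and other conformer together charged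

In the maple run target stood at 40.8% after 1.33 h and 41.5% after 15.0 h, so I read each run as a plateau and averaged it. Target plus isomer of the product, Y, averaged 87.4% in maple, 75.8% in cedar and 79.0% in oak. Their total charges c, substrate and other conformer together, were 0.134 M, 0.300 M and 0.250 M.

The bench rule says that the loss, 1 − Y, goes with c. It fails here: from maple to cedar c rose 2.24-fold, but the loss rose less, 1.92-fold, and each average is good to about 0.35 percentage points.

What held still was the ratio of lost to kept per molar of charge, b = (1/Y − 1)/c, my loss number. It came to 1.08 M⁻¹, 1.07 M⁻¹ and 1.06 M⁻¹, with a mean of 1.07 M⁻¹; oak, with its extra equivalents, fell in line. For the flask, c is 0.200 M, so Y = 1/(1 + bc) gives 82.4%. The selectivity for target read 47.5% of Y, so I committed to 39.1% target and 43.3% isomer of the product, and carried the plateau to the long time with little confidence.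

The forecast, by its own formula, gave 39.2% target and 43.2% isomer of the product at 15 h, and 39% target for the long time (range 0% to 60%), holding that “Total concentration, not the equivalents, sets the loss”. The flask gave 39.1% target and 43.0% isomer of the product at 15 h, and 39.1% target for the long time.

    substrate ⇌ other conformer, settled at all times (K = 1.50)
    substrate → target (k = 0.00140 s⁻¹)
    other conformer → isomer of the product (k = 0.0450 s⁻¹)
    target ⇌ isomer of the product (K = 1.10, k = 0.00310 s⁻¹)
    2 substrate → self-condensation product (k = 0.200 M⁻¹ s⁻¹)

In the flask, b came to 1.09 M⁻¹, with self-condensation product at 17.9%, each counted as the two it holds. At the charge of the flask, the step to self-condensation product drained the pool of substrate and other conformer at 0.464 of the rate of the two first-order steps from that pool together. For the neighbour flask at 0.25 M of substrate, equivalents held, b gave 65.2% for target plus isomer of the product, and that flask stood at 66.4%.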